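## The problem

The target is an unsymmetrical ether of two 6,8-dihydroxy-7-methoxy-3-methylisochroman-1-ones: C4 of unit A is bonded through oxygen to C6' of unit B (primed atoms), and C4' of unit B carries a free hydroxyl. Each half holds two adjacent stereocentres: (3R,4S) in unit A, with methyl and aryloxy trans, and (3'R,4'R) in unit B, with methyl and hydroxyl cis. Within a pair one centre can direct the other, but the pairs are separated by the ether oxygen and a benzene ring, so the absolute sense of each pair must come from a reagent. Both benzene rings have the oxygen pattern of 3,5-dihydroxy-4-methoxybenzoic acid (1), but the ring carbon that bears C4 (C4') lies para to the methoxyl and the lactone carbonyl sits on the neighbouring carbon C8a (C8a'). The carboxyl carbon of 1 must therefore become C4 (C4'), and C1 (C1') has to be introduced beside it. The benzylic C4–O and C4'–O bonds are fragile: base can move a 4-hydroxy lactone towards the five-membered phthalide isomer, activation of the oxygen invites loss of C3–H across C3–C4, and strong acid can ionise the para-methoxybenzylic carbon. O6' must also be told apart from O8', which is hydrogen-bonded to the C1' carbonyl. The feature that opens the key step lies in lactone B: O2' sits on C3' directly beside the oxygen-bearing C4', so at the ketone level of C4' the ring is a cyclic alpha-acyloxy ketone. Such a ketone is the product of a 1,2-acyloxy shift in an enol ester epoxide, here the spiro epoxide of a five-membered 3-ethylidenephthalide, and it leaves C3'–H acidic for a dynamic reduction.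

## Retrosynthesis

Isochromanone numbering is used for units A and B. Phthalides 8 and 12 keep phthalide numbering, in which C3 becomes C4 (C4'), and O5 and O7 become O6 (O6') and O8 (O8').

**18 to 17.** Only three methoxymethyl (MOM) ethers, on O6, O8 and O8', separate the target 18 from 17. Acetals are preferred to benzyl ethers because their removal needs neither hydrogenolysis, which would endanger the two benzylic C–O bonds, nor base, which would threaten the 4'-hydroxy lactone. The forward step must be an acid-catalysed acetal exchange mild enough to spare the C4 ether.

**17 to 16.** The C4'–H bond is removed, giving the isochroman-1',4'-dione 16. Because C3' of 16 lies between the ketone and the lactone oxygen and epimerises easily, one asymmetric transfer hydrogenation with dynamic kinetic resolution can set C3' and C4' together. Setting the pair by dihydroxylation of an open-chain alkene would leave a diol that can lactonise in two directions; in 16 the six-membered lactone is already in place when the carbinol appears. The precursor has two stereocentres fewer. The reduction must be governed by the catalyst and not by the remote unit A, and must be cis selective.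

**16 to 15 (key disconnection).** The ester bond O2'–C3' is cut and the acyl oxygen is returned to C4', which contracts the six-membered keto lactone to the five-membered spiro epoxide 15. This is preferred to closing the six-membered lactone by esterification of an open hydroxy acid, because the enol lactone behind 15 is flat, free of stereocentres and available by a ring closure that cannot go astray regiochemically. The forward step must favour acyl migration over hydride shift and must spare the acetals and the C4 ether.

**15 to 14 to 13.** The oxirane oxygen is removed to give the (Z)-ethylidenephthalide 14, and the MOM group on O8' is removed to give phenol 13. The oxidation must be neutral, and the phenol is capped first so that it does not compete for the oxidant.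

**13 to 11 and 12.** The C4–O bond is cut with inversion, giving the cis alcohol 11 and the diphenol 12. The neighbouring cut, at the aryl C6'–O bond, would need a copper-mediated arylation of the trans alcohol with retention. For that, ring B would have to exchange its C6' oxygen for boron, and a base-sensitive hydroxy lactone would have to act as nucleophile. The chosen cut uses the native phenol, and the cis alcohol it needs has the same relative and absolute configuration as unit B, so one reduction protocol serves both halves. The two fragments are of equal size. The forward step must give clean inversion without elimination and must select O5 of 12 over O7.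

**11 to 10 to 9 to 8.** Alcohol 11 is traced through dione 10 and spiro epoxide 9 to the bis-MOM ethylidenephthalide 8. These are the key disconnection and the reduction again, on the monomer, where they serve as a rehearsal.

**12 to 8.** The two MOM groups are removed, so both halves come from the single intermediate 8. The deprotection must not add a nucleophile across the enol lactone.

**8 to 6 and 7.** The aryl–carbonyl bond C7a–C1 and the acyl–oxygen bond C1–O2 are cut, giving iodo ketone 6 and carbon monoxide (7). Closing the phthalide by alkyne coupling onto an aryl halide beside a carboxyl group would need the halogen para to the methoxyl and the carboxyl next to it, the reverse of what 1 offers. With the native carboxyl as C1 the oxygens would fall on C5 to C7. The ketone route makes the carboxyl carbon of 1 into C3 of the phthalide and brings in C1 as 7.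

**6 to 5 to 2 and 3 to 1.** The iodine is removed to give the twofold-symmetric ketone 5, whose two free ring positions are equivalent, so no regiochemical question arises. The ethyl–carbonyl bond is cut, giving ester 2 and ethylmagnesium bromide (3) through Weinreb amide 4, and 2 is the fully MOM-protected form of acid 1.

## Roads not taken

**Alternative 1:** Ring A itself would be the last ring made. The aromatic bond C4a–C8a is cut, opening unit A to a polyketide-like chain that already carries C3, C4 and the complete, protected unit B. In the forward direction the diketo dioxinone A1 would be heated with methanol. The acyl ketene released is captured as a methyl beta-keto ester, whose C8a methylene adds to the C4a ketone; dehydration and enolisation give the methyl resorcylate A2 with free C6 and C8 hydroxyls, ready to lactonise onto O3.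

- Merits: no protecting groups on ring A, no substitution on a crowded arene, and an ether bond that exists before the ring does. In these respects this road is better than the chosen plan, which spends steps on MOM ethers and makes the C4–O bond on a finished lactone.
- Weak points: in A1 the C4 stereocentre is the alpha carbon of the C4a ketone and carries an aryloxy group, with a silyloxy group beta to the same ketone, so the enolising aldol conditions threaten epimerisation and beta-elimination. The chain has a methoxylated carbon between two ketones and several aldol modes open. All four stereocentres must be made beforehand, and unit B would in practice need something like the ring expansion used here.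
- Comparison: against the protecting-group economy of this road, the chosen plan offers one aromatic intermediate 8 for both halves, stereocentres created late under catalyst control, and no epimerisable alpha-aryloxy ketone.

**Alternative 2:** Lactone A would come from the chiral pool and ring A would be annulated onto it, the cut running through C5–C4a and C8–C8a. D-Glucal A3 supplies C3 and C4 with the trans relationship and the correct absolute sense, its hydroxymethyl group becoming the C3 methyl. After arylation of O4 with unit B, oxidation to the unsaturated lactone and bromination, the dienophile A4 would react with the bis-silyloxy diene A5 in a Diels–Alder reaction. Loss of HBr and methanol would aromatise ring A to A6.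

- Merits: the C3/C4 pair needs no asymmetric reaction and cannot come out with the wrong sense, whereas the chosen plan relies on a catalytic reduction followed by an inversion. Here this road is the stronger one.
- Weak points: the O4–aryl bond must be formed on a secondary carbohydrate hydroxyl with retention, using an electron-rich, ortho-substituted aryl partner, an etherification the chosen plan avoids. Several steps go into deoxygenation and oxidation-state changes. A4 is a trisubstituted bromo enoate with an allylic aryloxy group, a slow dienophile for a sensitive diene, and on aromatisation the aryloxide can leave in place of bromide. Unit B still needs its own route.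
- Comparison: the chosen plan answers the pool-derived stereocentres with a reduction whose sense and cis selectivity are tested on monomer 10 before the dimer is committed, and it needs no second route for unit B.

**Alternative 3:** The heterocycle of unit A is cut at C3–C4 and C1–O2, leaving a benzaldehyde whose ortho methylene already carries the aryl ether, and a two-carbon aldehyde. Irradiation of A7 would give the photoenol by 1,5-hydrogen shift. Its hetero-Diels–Alder reaction with acetaldehyde A8, held on Ti(Oi-Pr)4 with a TADDOL ligand, would close the pyran ring as lactol A9 with both new stereocentres.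

- Merits: the ether bond is made by plain alkylation of a phenol with a primary benzylic halide, far easier than any substitution at the secondary C4, and the ring and both stereocentres of lactone A arise in one step. In both respects this road is better.
- Weak points: photoenols are trapped reliably by electron-poor alkenes, and an unactivated aliphatic aldehyde is a weak heterodienophile. The trans relationship and the absolute sense at C3 and C4 would rest on a chiral Lewis acid working inside a photochemical cascade beside a second aromatic chromophore. The product is a lactol, so an oxidation is added, and unit B must be complete beforehand.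
- Comparison: the chosen plan gives up the easy ether formation for a Mitsunobu inversion, and offers in return that every step, the stereo-determining ones included, belongs to a known reaction type.

Key step: step 11

Assumption: RuCl(p-cymene)[(S,S)-TsDPEN] is taken to deliver hydride to the C4 (C4') ketone in the same spatial sense as to 1-tetralone, which corresponds to 4R (4'R) here. If the sense proves opposite, the (R,R) complex would be used in steps 6 and 12.

Abbreviations: MOM, methoxymethyl; DMDO, dimethyldioxirane; DIAD, diisopropyl azodicarboxylate; TsDPEN, N-tosyl-1,2-diphenylethylenediamine.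

## Route

Step 1
Reactants: 1 3,5-dihydroxy-4-methoxybenzoic acid
Product: 2 methoxymethyl 4-methoxy-3,5-bis(methoxymethoxy)benzoate
Conditions: MOMCl (4 equiv), i-Pr2NEt, CH2Cl2, 0 °C to rt
Reagents that add atoms: chloromethyl methyl ether (MOMCl), COCCl
Why: Hünig's base generates the carboxylate and both phenoxides, which are alkylated by the reactive alpha-chloro ether (Williamson-type O-alkylation); the MOM ester formed beside the two ethers is an activated ester used in step 2, and the product keeps the twofold symmetry of 1.

Step 2
Reactants: 2 methoxymethyl 4-methoxy-3,5-bis(methoxymethoxy)benzoate; 3 ethylmagnesium bromide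
Product: 5 1-[4-methoxy-3,5-bis(methoxymethoxy)phenyl]propan-1-one, via Weinreb amide 4 (not isolated)
Conditions: MeNH(OMe)·HCl, i-PrMgCl, THF, −20 °C; then EtMgBr, −20 to 0 °C; aq NH4Cl
Reagents that add atoms: N,O-dimethylhydroxylamine hydrochloride, CNOC.Cl (its atoms remain only in intermediate 4)
Why: One-pot Weinreb ketone synthesis: the magnesium amide of N,O-dimethylhydroxylamine attacks the carbonyl of the activated MOM ester to give 4, and EtMgBr adds only once because the magnesium chelate of the tetrahedral adduct persists until work-up; an excess of 3 covers what the released formaldehyde equivalent consumes, and the aryl MOM ethers are inert to both organomagnesium reagents.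

Step 3
Reactants: 5 1-[4-methoxy-3,5-bis(methoxymethoxy)phenyl]propan-1-one
Product: 6 1-[2-iodo-4-methoxy-3,5-bis(methoxymethoxy)phenyl]propan-1-one
Conditions: N-iodosuccinimide (1.05 equiv), CF3CO2H (10 mol %), MeCN, 0 °C to rt
Reagents that add atoms: N-iodosuccinimide, O=C1CCC(=O)N1I
Why: Electrophilic aromatic iodination: C2 and C6 of 5 are equivalent by symmetry and each lies ortho to one MOM ether and para to the other, so a single mono-iodide is expected with one equivalent of reagent; the ketone alpha carbon is not iodinated under these weakly acidic, non-enolising conditions.

Step 4
Reactants: 6 1-[2-iodo-4-methoxy-3,5-bis(methoxymethoxy)phenyl]propan-1-one; 7 carbon monoxide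
Product: 8 (3Z)-3-ethylidene-6-methoxy-5,7-bis(methoxymethoxy)-2-benzofuran-1(3H)-one
Conditions: PdCl2(PPh3)2 (5 mol %), CO (20 atm), Et3N, DMF, 100 °C
Reagents that add atoms: none
Why: Palladium-catalysed carbonylative cyclisation of an ortho-iodoaryl alkyl ketone: oxidative addition and CO insertion give an aroylpalladium species that is captured by the enol oxygen of the neighbouring propanoyl group (5-exo closure with the enol double bond outside the ring), whereas C-acylation to an indanedione would be an enol-endo closure; the Z isomer, with the methyl turned away from C4–H, is the more stable one, and the alkene geometry has no bearing on later steps.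

Step 5
Reactants: 8 (3Z)-3-ethylidene-6-methoxy-5,7-bis(methoxymethoxy)-2-benzofuran-1(3H)-one
Product: 10 racemic 7-methoxy-6,8-bis(methoxymethoxy)-3-methyl-1H-isochromene-1,4(3H)-dione, via spiro epoxide 9 (not isolated)
Conditions: DMDO (acetone), CH2Cl2, 0 °C; evaporate; TsOH (5 mol %), CH2Cl2, rt
Reagents that add atoms: dimethyldioxirane, CC1(C)OO1
Why: The dioxirane transfers oxygen to the electron-rich enol lactone double bond under neutral conditions, and catalytic acid then converts the enol ester epoxide 9 into the alpha-acyloxy ketone by 1,2-acyloxy shift, enlarging the phthalide to the six-membered keto lactone (mechanism as in step 11, for which this step is the rehearsal); C3 is formed as a racemate and stays labile, as intended.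

Step 6
Reactants: 10 racemic 7-methoxy-6,8-bis(methoxymethoxy)-3-methyl-1H-isochromene-1,4(3H)-dione
Product: 11 (3R,4R)-4-hydroxy-7-methoxy-6,8-bis(methoxymethoxy)-3-methyl-3,4-dihydro-1H-isochromen-1-one (cis)
Conditions: RuCl(p-cymene)[(S,S)-TsDPEN] (2 mol %), HCO2H–Et3N (5:2), CH2Cl2, 30 °C
Reagents that add atoms: none
Why: Noyori–Ikariya asymmetric transfer hydrogenation with dynamic kinetic resolution: C3–H of 10, flanked by the ketone and the lactone oxygen, exchanges through the enol in the amine–formate medium, the catalyst delivers hydride to one face of the aryl ketone (aryl/alkyl discrimination as for 1-tetralone, here giving 4R), and only the C3 epimer whose methyl lies opposite the incoming hydride is reduced fast, so the cis (3R,4R) alcohol should result; the lactone carbonyl is not reduced.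

Step 7
Reactants: 8 (3Z)-3-ethylidene-6-methoxy-5,7-bis(methoxymethoxy)-2-benzofuran-1(3H)-one
Product: 12 (3Z)-3-ethylidene-5,7-dihydroxy-6-methoxy-2-benzofuran-1(3H)-one
Conditions: NaHSO4·SiO2, CH2Cl2, rt
Reagents that add atoms: none
Why: Brønsted-acid cleavage of aryl MOM acetals on a solid acid; the heterogeneous, aprotic conditions are chosen so that no alcohol is present to add across the enol lactone.

Step 8
Reactants: 11 (3R,4R)-4-hydroxy-7-methoxy-6,8-bis(methoxymethoxy)-3-methyl-3,4-dihydro-1H-isochromen-1-one; 12 (3Z)-3-ethylidene-5,7-dihydroxy-6-methoxy-2-benzofuran-1(3H)-one
Product: 13 (3R,4S)-4-{[(3Z)-3-ethylidene-7-hydroxy-6-methoxy-1-oxo-1,3-dihydro-2-benzofuran-5-yl]oxy}-7-methoxy-6,8-bis(methoxymethoxy)-3-methyl-3,4-dihydro-1H-isochromen-1-one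
Conditions: PPh3, DIAD, THF, 0 °C to rt (12 in slight excess)
Reagents that add atoms: none
Why: Mitsunobu etherification: the oxyphosphonium ion of the secondary benzylic alcohol is displaced by phenoxide from the face opposite the leaving group, which is also the face away from the C3 methyl, so C4 is inverted to S and the trans ether results; of the two phenols of 12, O5 (para to the lactone carbonyl, more acidic and unencumbered) should react while O7 is held in a hydrogen bond to the carbonyl, and the electron-withdrawing ortho carbonyl of 11 disfavours ionisation at C4.

Step 9
Reactants: 13 the phenol from step 8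
Product: 14 (3R,4S)-4-{[(3Z)-3-ethylidene-6-methoxy-7-(methoxymethoxy)-1-oxo-1,3-dihydro-2-benzofuran-5-yl]oxy}-7-methoxy-6,8-bis(methoxymethoxy)-3-methyl-3,4-dihydro-1H-isochromen-1-one
Conditions: MOMCl, i-Pr2NEt, CH2Cl2, 0 to 40 °C
Reagents that add atoms: chloromethyl methyl ether (MOMCl), COCCl
Why: Williamson-type O-alkylation of the remaining, hydrogen-bonded phenol with the reactive chloro ether under amine base; capping O8' keeps the phenol from competing for the oxidant in step 10, and the lactones and the enol lactone are inert to these conditions.

Step 10
Reactants: 14 the tris-MOM ethylidenephthalide ether from step 9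
Product: 15 spiro epoxide of 14: unit A as in 14, bonded through O to C6 of 5-methoxy-4-(methoxymethoxy)-3'-methyl-3-oxo-3H-spiro[2-benzofuran-1,2'-oxirane] (two diastereomers at the oxirane)
Conditions: DMDO (acetone), CH2Cl2, 0 °C; evaporate
Reagents that add atoms: dimethyldioxirane, CC1(C)OO1
Why: Epoxidation by dimethyldioxirane of the enol lactone double bond, the only alkene in 14; the neutral conditions leave acetone as the sole by-product and spare the acid-labile spiro epoxide, and attack on both faces gives two diastereomers, which is harmless because both oxirane centres lose their configuration in step 11.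

Step 11
Reactants: 15 the spiro epoxide from step 10
Product: 16 (3R,4S)-7-methoxy-4-{[7-methoxy-8-(methoxymethoxy)-3-methyl-1,4-dioxo-3,4-dihydro-1H-isochromen-6-yl]oxy}-6,8-bis(methoxymethoxy)-3-methyl-3,4-dihydro-1H-isochromen-1-one (both C3' epimers)
Conditions: TsOH (anhydrous, 10 mol %), CH2Cl2, rt to 40 °C
Reagents that add atoms: none
Why: Protonation of the oxirane oxygen weakens its bond to the spiro carbon C4', which carries the aryl ring and the lactone oxygen and so takes the positive charge; the acyl group then passes from the oxygen on C4' to the oxygen on C3' while C4' becomes the ketone carbon. This is the acid-catalysed rearrangement of an enol ester epoxide to an alpha-acyloxy ketone, known in this form as the conversion of alkylidenephthalide epoxides into isochroman-1,4-diones. The open-chain picture, in which the ester carbonyl oxygen displaces the oxirane oxygen at C3' through a dioxolanylium ion, is less likely here because the phthalide holds that oxygen away from C3' and the bridged cation would be strained; the stepwise acyl transfer (directly, or through the ring-opened acylium ion or hydroxy keto acid) leads to the same constitution. The new O2'–C3' ester linkage closes the ring C1'–O2'–C3'–C4'–C4a'–C8a' by 6-exo-trig attack of the C3' oxygen on C1' (6-exo-tet if a carboxyl oxygen attacks C3'), and the five-membered lactone bond to C4' is given up for the C4' carbonyl. No stereocentre is fixed: C3' appears as both epimers and remains labile beside the ketone, so retention or inversion at C3' is immaterial and step 12 can use the mixture. The selectivity needed is acyl transfer over 1,2-hydride shift from C3' to C4' and over loss of the MOM acetals; the acyl group sits on the carbon next to the receiving oxygen, the conjugated aryl ketone in an unstrained six-membered lactone is the thermodynamic sink, and capture of the cation by adventitious water only leads to the hydroxy keto acid that lactonises to the same dione. Anhydrous catalytic acid without a nucleophilic solvent should leave the acetals and the C4 ether of unit A alone, and the same reaction will already have been run on the simpler epoxide 9 in step 5.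

Step 12
Reactants: 16 the dimeric dione from step 11
Product: 17 (3R,4S)-4-{[(3R,4R)-4-hydroxy-7-methoxy-8-(methoxymethoxy)-3-methyl-1-oxo-3,4-dihydro-1H-isochromen-6-yl]oxy}-7-methoxy-6,8-bis(methoxymethoxy)-3-methyl-3,4-dihydro-1H-isochromen-1-one
Conditions: RuCl(p-cymene)[(S,S)-TsDPEN] (3 mol %), HCO2H–Et3N (5:2), CH2Cl2, 30 °C
Reagents that add atoms: none
Why: The same asymmetric transfer hydrogenation with dynamic kinetic resolution as in step 6: C3' epimerises through the enol, the catalyst fixes 4'R by its own facial preference, independent of the remote unit A, and hydride delivery anti to the C3' methyl fixes 3'R in the cis product; the unit A lactone, its benzylic ether and the MOM acetals are untouched by the formate reductant.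

Step 13
Reactants: 17 the tris-MOM ether of the target from step 12
Product: 18 (3R,4S)-4-{[(3R,4R)-4,8-dihydroxy-7-methoxy-3-methyl-1-oxo-3,4-dihydro-1H-isochromen-6-yl]oxy}-6,8-dihydroxy-7-methoxy-3-methyl-3,4-dihydro-1H-isochromen-1-one (target)
Conditions: HCl (1.25 M in MeOH), MeOH–THF, 0 °C to rt
Reagents that add atoms: none
Why: Acid-catalysed acetal exchange transfers the three methoxymethyl groups to methanol as dimethoxymethane; the MOM ethers ortho to the lactone carbonyls go first and the phenols freed at C8 and C8' then hydrogen-bond to those carbonyls, which holds both six-membered lactones, while dilute acid at room temperature should leave the C4 aryl ether and the C4' carbinol intact.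

## Compound list

1 | 3,5-dihydroxy-4-methoxybenzoic acid | COc1c(O)cc(cc1O)C(=O)O | starting material
2 | methoxymethyl 4-methoxy-3,5-bis(methoxymethoxy)benzoate | COCOC(=O)c1cc(OCOC)c(OC)c(OCOC)c1 | intermediate
3 | ethylmagnesium bromide | CC[Mg]Br | starting material
4 | N,4-dimethoxy-N-methyl-3,5-bis(methoxymethoxy)benzamide (Weinreb amide, not isolated) | CON(C)C(=O)c1cc(OCOC)c(OC)c(OCOC)c1 | intermediate
5 | 1-[4-methoxy-3,5-bis(methoxymethoxy)phenyl]propan-1-one | CCC(=O)c1cc(OCOC)c(OC)c(OCOC)c1 | intermediate
6 | 1-[2-iodo-4-methoxy-3,5-bis(methoxymethoxy)phenyl]propan-1-one | CCC(=O)c1cc(OCOC)c(OC)c(OCOC)c1I | intermediate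
7 | carbon monoxide | [C-]#[O+] | starting material
8 | (3Z)-3-ethylidene-6-methoxy-5,7-bis(methoxymethoxy)-2-benzofuran-1(3H)-one | C/C=C1\OC(=O)c2c(OCOC)c(OC)c(OCOC)cc12 | intermediate
9 | racemic 5-methoxy-4,6-bis(methoxymethoxy)-3'-methyl-3H-spiro[2-benzofuran-1,2'-oxiran]-3-one (spiro epoxide of 8, not isolated) | COCOc1cc2c(c(OCOC)c1OC)C(=O)OC23OC3C | intermediate
10 | racemic 7-methoxy-6,8-bis(methoxymethoxy)-3-methyl-1H-isochromene-1,4(3H)-dione (C3 labile) | COCOc1cc2c(c(OCOC)c1OC)C(=O)OC(C)C2=O | intermediate
11 | (3R,4R)-4-hydroxy-7-methoxy-6,8-bis(methoxymethoxy)-3-methyl-3,4-dihydro-1H-isochromen-1-one (cis) | COCOc1cc2c(c(OCOC)c1OC)C(=O)O[C@H](C)[C@@H]2O | intermediate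
12 | (3Z)-3-ethylidene-5,7-dihydroxy-6-methoxy-2-benzofuran-1(3H)-one | C/C=C1\OC(=O)c2c(O)c(OC)c(O)cc12 | intermediate
13 | (3R,4S)-4-{[(3Z)-3-ethylidene-7-hydroxy-6-methoxy-1-oxo-1,3-dihydro-2-benzofuran-5-yl]oxy}-7-methoxy-6,8-bis(methoxymethoxy)-3-methyl-3,4-dihydro-1H-isochromen-1-one | COc1c(OCOC)cc2c(c1OCOC)C(=O)O[C@H](C)[C@H]2Oc1cc2c(c(O)c1OC)C(=O)O/C2=C\C | intermediate
14 | (3R,4S)-4-{[(3Z)-3-ethylidene-6-methoxy-7-(methoxymethoxy)-1-oxo-1,3-dihydro-2-benzofuran-5-yl]oxy}-7-methoxy-6,8-bis(methoxymethoxy)-3-methyl-3,4-dihydro-1H-isochromen-1-one | COc1c(OCOC)cc2c(c1OCOC)C(=O)O[C@H](C)[C@H]2Oc1cc2c(c(OCOC)c1OC)C(=O)O/C2=C\C | intermediate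
15 | spiro epoxide of 14 (unit A (3R,4S); two diastereomers at the oxirane) | COc1c(OCOC)cc2c(c1OCOC)C(=O)O[C@H](C)[C@H]2Oc1cc2c(c(OCOC)c1OC)C(=O)OC23OC3C | intermediate
16 | (3R,4S)-7-methoxy-4-{[7-methoxy-8-(methoxymethoxy)-3-methyl-1,4-dioxo-3,4-dihydro-1H-isochromen-6-yl]oxy}-6,8-bis(methoxymethoxy)-3-methyl-3,4-dihydro-1H-isochromen-1-one (C3' epimers) | COc1c(OCOC)cc2c(c1OCOC)C(=O)O[C@H](C)[C@H]2Oc1cc2c(c(OCOC)c1OC)C(=O)OC(C)C2=O | intermediate
17 | (3R,4S)-4-{[(3R,4R)-4-hydroxy-7-methoxy-8-(methoxymethoxy)-3-methyl-1-oxo-3,4-dihydro-1H-isochromen-6-yl]oxy}-7-methoxy-6,8-bis(methoxymethoxy)-3-methyl-3,4-dihydro-1H-isochromen-1-one | COc1c(OCOC)cc2c(c1OCOC)C(=O)O[C@H](C)[C@H]2Oc1cc2c(c(OCOC)c1OC)C(=O)O[C@H](C)[C@@H]2O | intermediate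
18 | (3R,4S)-4-{[(3R,4R)-4,8-dihydroxy-7-methoxy-3-methyl-1-oxo-3,4-dihydro-1H-isochromen-6-yl]oxy}-6,8-dihydroxy-7-methoxy-3-methyl-3,4-dihydro-1H-isochromen-1-one | COc1c(O)cc2c(c1O)C(=O)O[C@H](C)[C@H]2Oc1cc2c(c(O)c1OC)C(=O)O[C@H](C)[C@@H]2O | target

## Step count and least certain steps

Total step count: 13. Longest linear sequence: 12 steps (steps 1 to 6 and 8 to 13); the branch to 12 (step 7) adds one step from 8.

**Key step, step 11.** The most likely failure is diversion of the C4' cation, by 1,2-hydride shift from C3' in place of acyl transfer, or slow loss of MOM acetals and ionisation at the C4 ether if more acid or heat is needed. The fallback sets out from 14 and avoids both acid and a cationic intermediate. Catalytic OsO4 with N-methylmorpholine N-oxide in aqueous acetone would dihydroxylate the enol lactone, and the hemiketal formed opens to the hydroxy keto acid 4-{[(3R,4S)-7-methoxy-6,8-bis(methoxymethoxy)-3-methyl-1-oxo-3,4-dihydro-1H-isochromen-4-yl]oxy}-6-(2-hydroxypropanoyl)-3-methoxy-2-(methoxymethoxy)benzoic acid F1. Carbodiimide lactonisation (EDC·HCl, 4-dimethylaminopyridine, CH2Cl2) of the C3' hydroxyl onto the acid would then close the six-membered ring, and the route is rejoined at 16.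

**Step 8.** Elimination across C3–C4 from the oxyphosphonium ion is the main danger, since the cis alcohol has C3–H anti to the leaving group. Slow displacement at the hindered C4 and alkylation of the wrong phenol are lesser ones. The fallback sets out from 11: trichloroacetonitrile with catalytic 1,8-diazabicyclo[5.4.0]undec-7-ene would give the trichloroacetimidate F2. With 12 and catalytic BF3·OEt2 at low temperature, substitution would run through the C4 benzylic cation, which the phenol should attack on the face away from the C3 methyl. The trans ether would then arise by substrate control in place of inversion, and the route is rejoined at 13.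

**Step 12.** Epimerisation at C3' may be too slow relative to reduction, or catalyst control may be eroded by the bulky aryloxy group at C6'; either would give a mixture of unit B stereoisomers. Translactonisation of the new hydroxy lactone in the amine medium is a further risk. Step 6 tests the catalyst sense and cis selectivity on the simpler dione 10 beforehand. The fallback sets out from 16: NaBH4 with CeCl3 in MeOH–THF at −78 °C, with hydride entering anti to the C3' methyl under substrate control, would give the two cis alcohols 17 and the (3'S,4'S) diastereomer F3. These differ as diastereomers because unit A is a single enantiomer, so they can be separated by chromatography. F3 is returned to 16 by Dess–Martin oxidation and recycled, and the route is rejoined at 17.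

**Step 4.** The aroylpalladium intermediate may fail to be captured by the enol oxygen of the hindered, twisted ketone and be diverted to reduction or intermolecular acylation. The fallback sets out from 6 and separates carbonylation from ring closure. Hydroxycarbonylation (PdCl2(PPh3)2, CO, water, Et3N, DMF) would give the keto acid 3-methoxy-2,4-bis(methoxymethoxy)-6-propanoylbenzoic acid F4. Warming F4 with acetic anhydride and NaOAc, the classical enol lactonisation of 2-acylbenzoic acids, would dehydrate it, and the route is rejoined at 8.

**Step 7.** Acid-promoted addition of water across the enol lactone, or alkylation of the electron-rich ring by the released formaldehyde, could consume the diphenol. The fallback sets out from 6 and changes the protecting groups before the phthalide exists. HCl in methanol would give 1-(3,5-dihydroxy-2-iodo-4-methoxyphenyl)propan-1-one F5, and tert-butyldimethylsilyl chloride with imidazole the bis(silyl ether) F6. Carbonylative cyclisation as in step 4 would then give the silylated ethylidenephthalide F7. Bu4NF buffered with acetic acid removes the silyl groups without acid or alcohol, and the route is rejoined at 12.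

## Further compounds

F1 | step 11 | 4-{[(3R,4S)-7-methoxy-6,8-bis(methoxymethoxy)-3-methyl-1-oxo-3,4-dihydro-1H-isochromen-4-yl]oxy}-6-(2-hydroxypropanoyl)-3-methoxy-2-(methoxymethoxy)benzoic acid (carbinol epimers) | COc1c(OCOC)cc2c(c1OCOC)C(=O)O[C@H](C)[C@H]2Oc1cc(C(=O)C(C)O)c(C(=O)O)c(OCOC)c1OC
F2 | step 8 | (3R,4R)-7-methoxy-6,8-bis(methoxymethoxy)-3-methyl-1-oxo-3,4-dihydro-1H-isochromen-4-yl 2,2,2-trichloroacetimidate | COCOc1cc2c(c(OCOC)c1OC)C(=O)O[C@H](C)[C@@H]2OC(=N)C(Cl)(Cl)Cl
F3 | step 12 | (3'S,4'S) diastereomer of 17 | COc1c(OCOC)cc2c(c1OCOC)C(=O)O[C@H](C)[C@H]2Oc1cc2c(c(OCOC)c1OC)C(=O)O[C@@H](C)[C@H]2O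
F4 | step 4 | 3-methoxy-2,4-bis(methoxymethoxy)-6-propanoylbenzoic acid | CCC(=O)c1cc(OCOC)c(OC)c(OCOC)c1C(=O)O
F5 | step 7 | 1-(3,5-dihydroxy-2-iodo-4-methoxyphenyl)propan-1-one | CCC(=O)c1cc(O)c(OC)c(O)c1I
F6 | step 7 | 1-[3,5-bis(tert-butyldimethylsilyloxy)-2-iodo-4-methoxyphenyl]propan-1-one | CCC(=O)c1cc(O[Si](C)(C)C(C)(C)C)c(OC)c(O[Si](C)(C)C(C)(C)C)c1I
F7 | step 7 | (3Z)-5,7-bis(tert-butyldimethylsilyloxy)-3-ethylidene-6-methoxy-2-benzofuran-1(3H)-one | C/C=C1\OC(=O)c2c(O[Si](C)(C)C(C)(C)C)c(OC)c(O[Si](C)(C)C(C)(C)C)cc12
A1 | alternative 1 | diketo dioxinone carrying the C3–C4 side chain and protected unit B | CC1(C)OC(=O)C=C(O1)C(OC)C(=O)CC(=O)[C@H](Oc1cc2c(c(OCOC)c1OC)C(=O)O[C@H](C)[C@@H]2O[Si](C)(C)C(C)(C)C)[C@@H](C)O[Si](CC)(CC)CC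
A2 | alternative 1 | methyl resorcylate of ring A with side chain and protected unit B | COC(=O)c1c(O)c(OC)c(O)cc1[C@H](Oc1cc2c(c(OCOC)c1OC)C(=O)O[C@H](C)[C@@H]2O[Si](C)(C)C(C)(C)C)[C@@H](C)O[Si](CC)(CC)CC
A3 | alternative 2 | D-glucal | OC[C@H]1OC=C[C@@H](O)[C@@H]1O
A4 | alternative 2 | 3-bromo-6-methyl-5,6-dihydro-2H-pyran-2-one carrying protected unit B on O5 (O4 of unit A) | O=C1O[C@H](C)[C@@H](Oc2cc3c(c(OCOC)c2OC)C(=O)O[C@H](C)[C@@H]3O[Si](C)(C)C(C)(C)C)C=C1Br
A5 | alternative 2 | 1,2-dimethoxy-1,3-bis(trimethylsilyloxy)buta-1,3-diene | C=C(O[Si](C)(C)C)C(OC)=C(OC)O[Si](C)(C)C
A6 | alternative 2 | dimer with unit A complete and unit B as C8' MOM ether and C4' silyl ether | COc1c(O)cc2c(c1O)C(=O)O[C@H](C)[C@H]2Oc1cc2c(c(OCOC)c1OC)C(=O)O[C@H](C)[C@@H]2O[Si](C)(C)C(C)(C)C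
A7 | alternative 3 | 3-methoxy-2,4-bis(methoxymethoxy)-6-(aryloxymethyl)benzaldehyde, aryl being protected unit B | COc1c(OCOC)cc(COc2cc3c(c(OCOC)c2OC)C(=O)O[C@H](C)[C@@H]3O[Si](C)(C)C(C)(C)C)c(C=O)c1OCOC
A8 | alternative 3 | acetaldehyde | CC=O
A9 | alternative 3 | C1 lactol of the protected dimer (C1 epimers) | COc1c(OCOC)cc2c(c1OCOC)C(O)O[C@H](C)[C@H]2Oc1cc2c(c(OCOC)c1OC)C(=O)O[C@H](C)[C@@H]2O[Si](C)(C)C(C)(C)C
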